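The easy step here is G meeting L to give G.L, so I start from it and add the other steps one at a time.

    G + X.G.L → Q (k1 = 0.024 M⁻¹ h⁻¹, Ea1 = 80.0 kJ mol⁻¹)
    X + G.L → X.G.L (k2 = 0.43 M⁻¹ h⁻¹, Ea2 = 70.0 kJ mol⁻¹)
    G + L → G.L (k3 = 0.99 M⁻¹ h⁻¹, Ea3 = 86.0 kJ mol⁻¹)
    (constants at 90 °C)

| setting | north-west | west | east | north |
|---|---|---|---|---|
| G | 0.10 M | 0.10 M | 0.10 M | 0.10 M |
| L | 2.00 equiv | 2.00 equiv | 2.00 equiv | 2.00 equiv |
| X | 1.20 equiv | 1.20 equiv | 1.20 equiv | 1.20 equiv |
| temperature | 30 °C |  | 60 °C | 90 °C |
| time | 25 h | 25 h | 25 h | 25 h |
| remark |  | at 90 °C until 20 h, from then on at 30 °C |  |  |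

- percentages count the G that a species holds: one Q counts as two
- the constants hold at 90 °C; other temperatures follow from the activation energies

- the best flask by amount of G.L, in percent of the G charged; "all alike" if 1.5 percentage points covers them all (north-west / west / east / north / all alike)
- amount of G.L at the end, in percent of the G charged, north-west
- amount of G.L at the end, in percent of the G charged, west
- amount of G.L at the end, in percent of the G charged, east
- amount of G.L at the end, in percent of the G charged, north

I carry one quantity: the lifetime of G.L against X, which is one over the constant of the step X + G.L times the starting c(X). This lifetime, a pseudo-first-order figure that holds c(X) at its start, is 19.4 h at 90 °C. G has its own lifetime against L, reckoned the same way from the starting c(L), of 5.05 h.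

With the main step alone, c(L) stays c(G) plus the excess, and the closed second-order form turns 92.6% of the G into G.L in west by the change at 20 h. In north it turns 95.6% by 25 h. In north-west, at 30 °C, the step G + L is slower by a factor of 280, and the same form gives 1.74%.

Now I add X. I take a G.L in west to be born, roughly, one G lifetime into the run, so I count it exposed for 0.771 lifetimes, and my first figure for G.L is 42.8% of the G. But each G.L lost takes one X with it, so c(X) falls. Taking the mean of its starting and reckoned final values stretches the lifetime and lifts my figure for west to 50.2%. The same reckoning, over 1.03 lifetimes, puts north at 44.5%.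

After its change, west is cold. There, reckoned from the starting c(X) and c(L), the lifetime of G.L is 1910 h, far longer than the remaining 5.00 h, and the lifetime of G is 1414 h, so I keep my figure for west. The last addition, G + X.G.L, has a constant of 0.024 M⁻¹ h⁻¹, smaller than the 0.43 M⁻¹ h⁻¹ of the step before it, and I leave it out. My figures set west above north by 5.7 percentage points, wider than the margin of 1.5 points. East I do not reckon by hand.

The forecast names west, with 1.73% in north-west, 51.5% in west, 27.1% in east and 46.7% in north. Of west's cold tail it says: "Cooling then nearly freezes it". Its west stands higher than my 50.2%, and its north higher than my 44.5%.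

The simulation gives west as the best flask, with 1.73% in north-west, 51.3% in west, 27.1% in east and 46.5% in north.

West's hot stretch spans 1.03 lifetimes of G.L, and west ends at 51.3%. In the neighbour of west charged with 0.060 M of G, the lifetime lengthens to 32.3 h. The same reckoning gives 82.0% made, 0.359 lifetimes exposed and 59.5% of G.L, and that flask ends at 57.1%.

The constants were chosen freely; what happens was integrated by code.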